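**Retrosynthetic overview**

1. Target ⇐ 7-O-benzoate cleavage ⇐ catechol by ortho-oxygenation of the 4'-phenol at C3' ⇐ 5'-(1,1-dimethylallyl) group by aromatic Claisen rearrangement of the 4'-O-prenyl ether.
2. The C3 stereocentre ⇐ iridium-catalysed asymmetric hydrogenation of an isoflav-3-ene; the 4'-O-benzyl group is then removed in the same flask.
3. Isoflav-3-ene ⇐ one-flask union of resorcinol monobenzoate with a 2-arylacrolein (masked as its diethyl acetal), templated by phenylboronic acid.
4. 2-Arylacrolein acetal ⇐ aryllithium from 4-bromo-3-methoxyphenol benzyl ether + ethyl diethoxyacetate, then Wittig methylenation.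
5. Ring order: rings A and B are bought; in the key flask a 1,3,2-benzodioxaborin closes first (C4–C4a bond) and is then traded for the pyran ring (O1–C2 bond); no other ring is made.

Assumption: isoflavan locants are used (O1, C2, C3, C4; primed locants on ring B), and the (4R,5R)-ThrePHOX iridium catalyst is taken to give the 3S series; its mirror image is used if the first run shows the opposite sense.

**Route**

Step 1
Reactants: 1 4-bromo-3-methoxyphenol
Product: 2 4-(benzyloxy)-1-bromo-2-methoxybenzene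
Conditions: BnBr (1.1 equiv), K2CO3 (1.5 equiv), acetone, reflux, 6 h
Reagents that add atoms: benzyl bromide, BrCc1ccccc1
Why: Williamson ether synthesis masks the future 4'-OH as a benzyl ether that survives the organolithium, Wittig and hot carboxylic acid steps and is later removed by hydrogenolysis.

Step 2
Reactants: 2 4-(benzyloxy)-1-bromo-2-methoxybenzene; 3 ethyl 2,2-diethoxyacetate
Product: 5 1-[4-(benzyloxy)-2-methoxyphenyl]-2,2-diethoxyethan-1-one, via aryllithium 4 (not isolated)
Conditions: n-BuLi (1.05 equiv), THF, −78 °C, 30 min; cannulate into 3 (1.5 equiv), THF, −78 °C, 1 h; H2O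
Reagents that add atoms: none
Why: Bromine–lithium exchange followed by acylation, in which the chelated tetrahedral adduct of the α,α-dialkoxy ester holds at −78 °C so that the ketone is released only on work-up (single addition).

Step 3
Reactants: 5 1-[4-(benzyloxy)-2-methoxyphenyl]-2,2-diethoxyethan-1-one
Product: 6 4-(benzyloxy)-1-(3,3-diethoxyprop-1-en-2-yl)-2-methoxybenzene
Conditions: Ph3PCH3Br (1.5 equiv), KOtBu (1.45 equiv), THF, 0 °C to rt, 4 h
Reagents that add atoms: methyltriphenylphosphonium bromide, C[P+](c1ccccc1)(c1ccccc1)c1ccccc1.[Br-]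
Why: Wittig methylenation of the aryl ketone gives the 2-arylacrolein in a storable acetal form, since free 2-arylacroleins polymerise.

Step 4
Reactants: 6 4-(benzyloxy)-1-(3,3-diethoxyprop-1-en-2-yl)-2-methoxybenzene; 7 3-hydroxyphenyl benzoate (resorcinol monobenzoate)
Product: 11 3-[4-(benzyloxy)-2-methoxyphenyl]-2H-chromen-7-yl benzoate, via free enal 8 (not isolated), via benzodioxaborin 9 (not isolated), via o-quinone methide 10 (not isolated)
Conditions: 6 (1.2 equiv), PhB(OH)2 (1.2 equiv, recovered), EtCO2H (1 equiv), toluene, reflux, Dean–Stark, 24 h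
Reagents that add atoms: none
Why: Phenylboronic acid ties the phenol oxygen and the aldehyde unmasked from the acetal into one boronate, so C–C bond formation is forced ortho to OH and para to the benzoate and closes the benzodioxaborin 9 (Nagata-type templated ortho-hydroxyalkylation); at reflux 9 loses PhBO by retro-[4+2] to the o-quinone methide 10, whose oxa-6π electrocyclisation onto the 2-arylvinyl unit closes the pyran ring, which gives two ring closures in one flask and extends the known enal-to-2H-chromene annulation to a 2-arylacrolein.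

Step 5
Reactants: 11 3-[4-(benzyloxy)-2-methoxyphenyl]-2H-chromen-7-yl benzoate
Product: 13 (3S)-3-(4-hydroxy-2-methoxyphenyl)-3,4-dihydro-2H-chromen-7-yl benzoate, via benzyl ether 12 (not isolated)
Conditions: [Ir(cod)((4R,5R)-ThrePHOX)][B(C6H3-3,5-(CF3)2)4] (1 mol %), H2 (50 bar), CH2Cl2, rt, 16 h (full conversion by HPLC); vent; Pd/C (10 %), EtOAc–MeOH, H2 (1 atm), rt, 3 h
Reagents that add atoms: none
Why: Iridium–phosphinite-oxazoline (Pfaltz-type) asymmetric hydrogenation of the unfunctionalised trisubstituted styrenyl olefin sets C3 as S by catalyst-controlled face selection, and the following Pd/C hydrogenolysis cleaves only the benzyl ether (aryl benzoate, chroman and C3 are untouched).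

Step 6
Reactants: 13 (3S)-3-(4-hydroxy-2-methoxyphenyl)-3,4-dihydro-2H-chromen-7-yl benzoate
Product: 14 (3S)-3-{2-methoxy-4-[(3-methylbut-2-en-1-yl)oxy]phenyl}-3,4-dihydro-2H-chromen-7-yl benzoate
Conditions: prenyl bromide (1.2 equiv), K2CO3 (1.5 equiv), acetone, rt, 8 h
Reagents that add atoms: 1-bromo-3-methylbut-2-ene (prenyl bromide), CC(C)=CCBr
Why: Williamson O-alkylation of the only free phenol, under carbonate/acetone conditions at room temperature that leave the aryl benzoate in place.

Step 7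
Reactants: 14 (3S)-3-{2-methoxy-4-[(3-methylbut-2-en-1-yl)oxy]phenyl}-3,4-dihydro-2H-chromen-7-yl benzoate
Product: 15 (3S)-3-[4-hydroxy-2-methoxy-5-(2-methylbut-3-en-2-yl)phenyl]-3,4-dihydro-2H-chromen-7-yl benzoate
Conditions: PhNEt2, 190 °C, sealed tube, Ar, 3 h
Reagents that add atoms: none
Why: Aromatic Claisen rearrangement ([3,3]) of the prenyl ether delivers the inverted 1,1-dimethylallyl group to C5', because the para position is blocked by the chromanyl group and the other ortho position (C3') is flanked by OMe and would have to take a quaternary carbon; C3 is not involved.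

Step 8
Reactants: 15 (3S)-3-[4-hydroxy-2-methoxy-5-(2-methylbut-3-en-2-yl)phenyl]-3,4-dihydro-2H-chromen-7-yl benzoate
Product: 17 (3S)-3-[3,4-dihydroxy-2-methoxy-5-(2-methylbut-3-en-2-yl)phenyl]-3,4-dihydro-2H-chromen-7-yl benzoate, via o-quinone 16 (not isolated)
Conditions: IBX (1.2 equiv), DMF, 0 °C to rt, dark, 2 h; then aq. Na2S2O4, EtOAc, 0 °C
Reagents that add atoms: 2-iodoxybenzoic acid (IBX), O=C1OI(=O)(O)c2ccccc12
Why: Regioselective ortho-oxygenation of a phenol by the pentavalent iodine reagent (oxygen transfer within the aryloxy–iodine intermediate) can only hit C3', the single free ortho position, and the o-quinone is reduced to the catechol in the same flask before it can tautomerise; the vinyl group, the aryl ester and C3 are untouched.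

Step 9
Reactants: 17 (3S)-3-[3,4-dihydroxy-2-methoxy-5-(2-methylbut-3-en-2-yl)phenyl]-3,4-dihydro-2H-chromen-7-yl benzoate
Product: 18 (3S)-3-[3,4-dihydroxy-2-methoxy-5-(2-methylbut-3-en-2-yl)phenyl]-3,4-dihydro-2H-chromen-7-ol
Conditions: n-BuNH2 (5 equiv), degassed THF–MeOH, rt, 4 h, Ar; cold aq. citric acid
Reagents that add atoms: none
Why: Aminolysis of the activated aryl benzoate frees the 7-OH under oxygen-free conditions without strong base or acid, so the catechol and the acid-sensitive ortho-(1,1-dimethylallyl)phenol survive and C3 stays S.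

**Compound list**

1 | 4-bromo-3-methoxyphenol | COc1cc(O)ccc1Br | starting material
2 | 4-(benzyloxy)-1-bromo-2-methoxybenzene | COc1cc(OCc2ccccc2)ccc1Br | intermediate
3 | ethyl 2,2-diethoxyacetate | CCOC(OCC)C(=O)OCC | starting material
4 | [4-(benzyloxy)-2-methoxyphenyl]lithium | [Li]c1ccc(OCc2ccccc2)cc1OC | intermediate (not isolated)
5 | 1-[4-(benzyloxy)-2-methoxyphenyl]-2,2-diethoxyethan-1-one | CCOC(OCC)C(=O)c1ccc(OCc2ccccc2)cc1OC | intermediate
6 | 4-(benzyloxy)-1-(3,3-diethoxyprop-1-en-2-yl)-2-methoxybenzene | CCOC(OCC)C(=C)c1ccc(OCc2ccccc2)cc1OC | intermediate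
7 | 3-hydroxyphenyl benzoate | O=C(Oc1cccc(O)c1)c1ccccc1 | starting material
8 | 2-[4-(benzyloxy)-2-methoxyphenyl]prop-2-enal | COc1cc(OCc2ccccc2)ccc1C(=C)C=O | intermediate (not isolated)
9 | 4-{1-[4-(benzyloxy)-2-methoxyphenyl]ethenyl}-2-phenyl-4H-1,3,2-benzodioxaborinin-7-yl benzoate (racemic) | O=C(Oc1ccc2C(OB(Oc2c1)c1ccccc1)C(=C)c1ccc(OCc3ccccc3)cc1OC)c1ccccc1 | intermediate (not isolated)
10 | 4-{2-[4-(benzyloxy)-2-methoxyphenyl]prop-2-en-1-ylidene}-3-oxocyclohexa-1,5-dien-1-yl benzoate | O=C1C=C(OC(=O)c2ccccc2)C=CC1=CC(=C)c1ccc(OCc2ccccc2)cc1OC | intermediate (not isolated)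
11 | 3-[4-(benzyloxy)-2-methoxyphenyl]-2H-chromen-7-yl benzoate | O=C(Oc1ccc2C=C(COc2c1)c1ccc(OCc3ccccc3)cc1OC)c1ccccc1 | intermediate
12 | (3S)-3-[4-(benzyloxy)-2-methoxyphenyl]-3,4-dihydro-2H-chromen-7-yl benzoate | COc1cc(OCc2ccccc2)ccc1[C@H]1COc2cc(OC(=O)c3ccccc3)ccc2C1 | intermediate (not isolated)
13 | (3S)-3-(4-hydroxy-2-methoxyphenyl)-3,4-dihydro-2H-chromen-7-yl benzoate | COc1cc(O)ccc1[C@H]1COc2cc(OC(=O)c3ccccc3)ccc2C1 | intermediate
14 | (3S)-3-{2-methoxy-4-[(3-methylbut-2-en-1-yl)oxy]phenyl}-3,4-dihydro-2H-chromen-7-yl benzoate | COc1cc(OCC=C(C)C)ccc1[C@H]1COc2cc(OC(=O)c3ccccc3)ccc2C1 | intermediate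
15 | (3S)-3-[4-hydroxy-2-methoxy-5-(2-methylbut-3-en-2-yl)phenyl]-3,4-dihydro-2H-chromen-7-yl benzoate | C=CC(C)(C)c1cc([C@H]2COc3cc(OC(=O)c4ccccc4)ccc3C2)c(OC)cc1O | intermediate
16 | (3S)-3-[2-methoxy-5-(2-methylbut-3-en-2-yl)-3,4-dioxocyclohexa-1,5-dien-1-yl]-3,4-dihydro-2H-chromen-7-yl benzoate | C=CC(C)(C)C1=CC([C@H]2COc3cc(OC(=O)c4ccccc4)ccc3C2)=C(OC)C(=O)C1=O | intermediate (not isolated)
17 | (3S)-3-[3,4-dihydroxy-2-methoxy-5-(2-methylbut-3-en-2-yl)phenyl]-3,4-dihydro-2H-chromen-7-yl benzoate | C=CC(C)(C)c1cc([C@H]2COc3cc(OC(=O)c4ccccc4)ccc3C2)c(OC)c(O)c1O | intermediate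
18 | (3S)-3-[3,4-dihydroxy-2-methoxy-5-(2-methylbut-3-en-2-yl)phenyl]-3,4-dihydro-2H-chromen-7-ol | C=CC(C)(C)c1cc([C@H]2COc3cc(O)ccc3C2)c(OC)c(O)c1O | target

**Totals and risks**

Total step count: 9. Longest linear sequence: 9 steps (1 to 18); 3 and 7 are commercial inputs.

Most likely to fail, first: step 4. The unmasked 2-arylacrolein can polymerise, the phenol can react at the carbon between its two oxygens (giving the 5-benzoyloxy isomer), and a 2-arylacrolein is untested in this annulation. The fallback sets out from 2 and 7 and makes the pyran ring and the C3–aryl bond separately. Bromine–lithium exchange of 2 and a trimethyl borate quench with acidic work-up give [4-(benzyloxy)-2-methoxyphenyl]boronic acid F1. Compound 7 is O-alkylated with propargyl bromide and K2CO3 to 3-(prop-2-yn-1-yloxy)phenyl benzoate F2, which is closed by 6-endo hydroarylation with Ph3PAuNTf2 in CH2Cl2 to 2H-chromen-7-yl benzoate F3. Rhodium-catalysed asymmetric hydroarylation of F3 with F1 ([RhCl(C2H4)2]2, a C2-symmetric chiral bicyclo[2.2.2]octadiene ligand of the enantiomer that gives 3S, K3PO4, dioxane–H2O, 60 °C) places the aryl group on C3 and sets the stereocentre in one event. This comes back to the route at 12, which is debenzylated as in the second half of step 5.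

Second: step 5. The ortho-methoxy group on the 3-aryl ring may lower the enantioselectivity of the iridium hydrogenation. The fallback sets out from 11. Hydroboration–oxidation (BH3·THF, then NaBO3) gives racemic trans-3-[4-(benzyloxy)-2-methoxyphenyl]-4-hydroxy-3,4-dihydro-2H-chromen-7-yl benzoate F4. Dess–Martin oxidation gives the isoflavanone 3-[4-(benzyloxy)-2-methoxyphenyl]-4-oxo-3,4-dihydro-2H-chromen-7-yl benzoate F5. Noyori–Ikariya transfer hydrogenation with dynamic kinetic resolution (RuCl(p-cymene)[(S,S)-TsDPEN], HCO2H–Et3N, EtOAc, rt) gives the cis alcohol (3S,4S)-3-[4-(benzyloxy)-2-methoxyphenyl]-4-hydroxy-3,4-dihydro-2H-chromen-7-yl benzoate F6. Hydrogenolysis (Pd/C, H2, trace AcOH) removes the benzylic hydroxyl and the benzyl ether and comes back to the route at 13.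

Third: step 8. The o-quinone 16 carries a benzylic hydrogen at C3 para to a quinone carbonyl and could tautomerise to a quinone methide, which would erode the stereocentre; the oxidation site is also hindered. The fallback sets out from 15 and never passes through a quinone. Magnesium-mediated ortho-formylation (MgCl2, Et3N, paraformaldehyde, MeCN, reflux) at the only free ortho position gives (3S)-3-[3-formyl-4-hydroxy-2-methoxy-5-(2-methylbut-3-en-2-yl)phenyl]-3,4-dihydro-2H-chromen-7-yl benzoate F7. Dakin oxidation (30 % H2O2, B(OH)3, cat. H2SO4, THF, rt) gives the aryl formate (3S)-3-[3-(formyloxy)-4-hydroxy-2-methoxy-5-(2-methylbut-3-en-2-yl)phenyl]-3,4-dihydro-2H-chromen-7-yl benzoate F8, which is cleaved in the same flask with aq. NaHCO3–MeOH. This comes back to the route at 17.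

**Further compounds**

F1 | step 4 | [4-(benzyloxy)-2-methoxyphenyl]boronic acid | COc1cc(OCc2ccccc2)ccc1B(O)O
F2 | step 4 | 3-(prop-2-yn-1-yloxy)phenyl benzoate | C#CCOc1cccc(OC(=O)c2ccccc2)c1
F3 | step 4 | 2H-chromen-7-yl benzoate | O=C(Oc1ccc2C=CCOc2c1)c1ccccc1
F4 | step 5 | rac-(3S,4R)-3-[4-(benzyloxy)-2-methoxyphenyl]-4-hydroxy-3,4-dihydro-2H-chromen-7-yl benzoate (trans, racemic; one enantiomer drawn) | COc1cc(OCc2ccccc2)ccc1[C@H]1COc2cc(OC(=O)c3ccccc3)ccc2[C@@H]1O
F5 | step 5 | 3-[4-(benzyloxy)-2-methoxyphenyl]-4-oxo-3,4-dihydro-2H-chromen-7-yl benzoate (racemic) | COc1cc(OCc2ccccc2)ccc1C1COc2cc(OC(=O)c3ccccc3)ccc2C1=O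
F6 | step 5 | (3S,4S)-3-[4-(benzyloxy)-2-methoxyphenyl]-4-hydroxy-3,4-dihydro-2H-chromen-7-yl benzoate | COc1cc(OCc2ccccc2)ccc1[C@H]1COc2cc(OC(=O)c3ccccc3)ccc2[C@H]1O
F7 | step 8 | (3S)-3-[3-formyl-4-hydroxy-2-methoxy-5-(2-methylbut-3-en-2-yl)phenyl]-3,4-dihydro-2H-chromen-7-yl benzoate | C=CC(C)(C)c1cc([C@H]2COc3cc(OC(=O)c4ccccc4)ccc3C2)c(OC)c(C=O)c1O
F8 | step 8 | (3S)-3-[3-(formyloxy)-4-hydroxy-2-methoxy-5-(2-methylbut-3-en-2-yl)phenyl]-3,4-dihydro-2H-chromen-7-yl benzoate | C=CC(C)(C)c1cc([C@H]2COc3cc(OC(=O)c4ccccc4)ccc3C2)c(OC)c(OC=O)c1O
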